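A direct plan would take the 5-deoxy ring-A ketone 1-[2-hydroxy-3-methoxy-4-(SEM-oxy)phenyl]ethanone A1 and condense it with 4-(prenyloxy)benzaldehyde A2 to chalcone A3.
Alkaline hydrogen peroxide would then close ring C to the 5-deoxyflavonol A4, and O3 would be prenylated to give A5.
The missing C5 oxygen would come last, by a carbonyl-directed C–H borylation–oxidation, followed by removal of the SEM group.
Its weakest steps would be:
- the late C5 hydroxylation: a chromone-directed borylation has no precedent, it must outrun hydroboration and undirected borylation at two prenyl ethers, and it would be tried on the most advanced material;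
- the oxidative chalcone cyclisation: flavonol, aurone and dihydroflavonol formation compete, so the ring closure is left to substrate bias;
- the SEM protection and removal: two steps with no gain in skeleton, the removal needing hot fluoride on the finished dihydroxyflavone.

Plan of the new route
- Retrosynthesis: remove the allyl ethers on O5 and O7 and the prenyl group on O3, cut the C3–C4 bond of ring C as an acyl-anion acylation, then cut the O1–C2 ether bond.
- This leaves a ring-A salicylaldehyde with all four ring-A oxygens and C4, and a mandelate with C2, C3, ring B and the 4'-prenyl ether.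
- Rings A and B are bought; ring C is the only ring made, first the O1–C2 ether bond, last the C3–C4 carbon–carbon bond. C2–C3 and C4–C4a are never formed.
- Enabling feature: C3 and C4 are neighbouring carbons at the carbonyl level (a flavonol is the enol of a chromane-3,4-dione with an acidic C2–H). The formyl carbon on C4a and a carboxyl carbon, both electrophiles, can therefore be joined by polarity reversal at C4.
- The 8-methoxy group enters in step 3, ortho to the chelated hydroxyl of a phloroglucinol aldehyde. No late C–H oxidation, no oxidative chalcone closure and no silyl group occur; the only protecting groups are two allyl ethers removed with Pd(PPh3)4.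

Key step: step 6

Remark: allyl = prop-2-enyl, prenyl = 3-methylbut-2-enyl. Mandelate 5 is used as the racemate; its stereocentre (the future C2) becomes sp2 in step 6, and the target has no stereocentre.

Step 1
Reactants: 1 2,4,6-trihydroxybenzaldehyde
Product: 2 2-hydroxy-4,6-bis(allyloxy)benzaldehyde
Conditions: allyl bromide (2.1 equiv), K2CO3 (2.2 equiv), acetone, reflux
Reagents that add atoms: allyl bromide (3-bromoprop-1-ene), C=CCBr
Why: Williamson O-alkylation, in which the 4-hydroxyl (para to the formyl group) and one ortho hydroxyl should react, while the last ortho hydroxyl is held in a hydrogen bond to the aldehyde and should stay free with a limited amount of halide.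

Step 2
Reactants: 2 2-hydroxy-4,6-bis(allyloxy)benzaldehyde
Product: 3 2-hydroxy-3-iodo-4,6-bis(allyloxy)benzaldehyde
Conditions: N-iodosuccinimide (1.05 equiv), MeCN, 0 °C to rt, dark
Reagents that add atoms: N-iodosuccinimide, O=C1CCC(=O)N1I
Why: electrophilic aromatic iodination, which should go to C3 because it is ortho to the free phenol and flanked by one ether only, whereas C5 lies between two allyloxy groups (the known 3-halogenation of 2-hydroxy-4,6-dialkoxyaryl carbonyl compounds); the isolated allyl alkenes react far more slowly with NIS than the trioxygenated ring.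

Step 3
Reactants: 3 2-hydroxy-3-iodo-4,6-bis(allyloxy)benzaldehyde
Product: 4 2-hydroxy-3-methoxy-4,6-bis(allyloxy)benzaldehyde
Conditions: NaOMe (6 equiv), CuBr (0.2 equiv), MeOH/DMF (1:3), 100 °C; then 1 M HCl (work-up)
Reagents that add atoms: sodium methoxide, [Na+].[O-]C
Why: copper-catalysed Ullmann-type methoxylation of an aryl iodide, the reaction type that turns 5-halovanillins into syringaldehyde; the substrate reacts as its phenoxide, which shields the aldehyde from methoxide, and allyl aryl ethers should neither isomerise with methoxide in methanol nor undergo Claisen rearrangement at this temperature.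

Step 4
Reactants: 5 methyl 2-hydroxy-2-(4-hydroxyphenyl)acetate (methyl 4-hydroxymandelate, racemic)
Product: 6 methyl 2-hydroxy-2-[4-(prenyloxy)phenyl]acetate (racemic)
Conditions: prenyl bromide (1.1 equiv), K2CO3 (1.3 equiv), acetone, 50 °C
Reagents that add atoms: prenyl bromide (1-bromo-3-methylbut-2-ene), CC(C)=CCBr
Why: Williamson ether synthesis, in which carbonate ionises only the phenol and leaves the secondary alcohol untouched.

Step 5
Reactants: 4 2-hydroxy-3-methoxy-4,6-bis(allyloxy)benzaldehyde; 6 methyl 2-hydroxy-2-[4-(prenyloxy)phenyl]acetate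
Product: 7 methyl 2-[2-formyl-6-methoxy-3,5-bis(allyloxy)phenoxy]-2-[4-(prenyloxy)phenyl]acetate (racemic)
Conditions: PPh3 (1.3 equiv), DIAD (1.3 equiv), toluene/THF, 0 °C to rt
Reagents that add atoms: none
Why: Mitsunobu etherification, in which the chelated salicylaldehyde hydroxyl is acidic enough to protonate the betaine and the oxyphosphonium ion of the 4-alkoxymandelate is an activated benzylic electrophile next to an ester; the configuration at the new ether carbon does not matter because it is racemic and is erased in step 6.

Step 6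
Reactants: 7 methyl 2-[2-formyl-6-methoxy-3,5-bis(allyloxy)phenoxy]-2-[4-(prenyloxy)phenyl]acetate
Product: 9 3-hydroxy-8-methoxy-5,7-bis(allyloxy)-2-[4-(prenyloxy)phenyl]-4H-chromen-4-one, via chromane-3,4-dione 8 (not isolated)
Conditions: 3-benzyl-5-(2-hydroxyethyl)-4-methylthiazolium chloride (20 mol%), Et3N (2 equiv), 1,4-dioxane, 60 °C, under argon
Reagents that add atoms: none
Why: Proposed new method: the thiazol-2-ylidene freed by Et3N adds to the formyl carbon of 7 and a proton shift gives the Breslow enaminol, an acyl-anion equivalent at C4, which attacks the ester carbonyl carbon (C3); methoxide and then the carbene leave, and dione 8 tautomerises through its acidic C2–H (between O1, ring B and the C3 carbonyl) to flavonol 9, which makes the sequence irreversible. The closest known reaction types are the carbene-catalysed intramolecular crossed benzoin of 2-(2-oxoalkoxy)benzaldehydes to 3-hydroxychroman-4-ones and the intramolecular aldehyde–nitrile coupling of 2-(cyanomethoxy)benzaldehydes to 3-aminochromones; an ester as the acceptor, leading to a 3-hydroxychromone, has not been shown. Ring C closes at the C3–C4 carbon–carbon bond by 6-exo-trig attack on the ester carbonyl, the O1–C2 bond being already in place. No new stereocentre is formed and the one in 7 is lost. The step needs the acyl anion to form at a hindered, electron-rich aldehyde and to choose the ester over the alkene of the allyloxy group ortho to the formyl group and over dimerisation: the small thiazolylidene, the two ortho substituents that block homo-benzoin, the α-aryloxy activation of an ester held in a six-membered transition state, and a temperature well below the 120 °C at which carbene-catalysed hydroacylation of unactivated alkenes sets in should secure this. Aldol addition of the ester enolate to the aldehyde is reversible under Et3N and should feed back into 7.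

Step 7
Reactants: 9 3-hydroxy-8-methoxy-5,7-bis(allyloxy)-2-[4-(prenyloxy)phenyl]-4H-chromen-4-one
Product: 10 8-methoxy-3-(prenyloxy)-2-[4-(prenyloxy)phenyl]-5,7-bis(allyloxy)-4H-chromen-4-one
Conditions: prenyl bromide (1.3 equiv), K2CO3 (2 equiv), acetone, 50 °C
Reagents that add atoms: prenyl bromide (1-bromo-3-methylbut-2-ene), CC(C)=CCBr
Why: Williamson O-alkylation of the acidic 3-hydroxyl of the flavonol, the only free hydroxyl in 9.

Step 8
Reactants: 10 8-methoxy-3-(prenyloxy)-2-[4-(prenyloxy)phenyl]-5,7-bis(allyloxy)-4H-chromen-4-one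
Product: 11 5,7-dihydroxy-8-methoxy-3-(prenyloxy)-2-[4-(prenyloxy)phenyl]-4H-chromen-4-one (5,7-dihydroxy-8-methoxy-3,4'-diprenyloxyflavone)
Conditions: Pd(PPh3)4 (5 mol%), morpholine (6 equiv), THF, rt
Reagents that add atoms: none
Why: Tsuji–Trost-type deallylation, in which zerovalent palladium ionises the two unsubstituted allyl aryl ethers to π-allyl complexes that morpholine captures, while the prenyl ethers carry a trisubstituted alkene that binds palladium poorly and should ionise far more slowly; no acid, hydrogen or fluoride touches the product.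

**Compound list**
1 | 2,4,6-trihydroxybenzaldehyde | O=Cc1c(O)cc(O)cc1O | starting material
2 | 2-hydroxy-4,6-bis(allyloxy)benzaldehyde | O=Cc1c(O)cc(OCC=C)cc1OCC=C | intermediate
3 | 2-hydroxy-3-iodo-4,6-bis(allyloxy)benzaldehyde | O=Cc1c(O)c(I)c(OCC=C)cc1OCC=C | intermediate
4 | 2-hydroxy-3-methoxy-4,6-bis(allyloxy)benzaldehyde | O=Cc1c(O)c(OC)c(OCC=C)cc1OCC=C | intermediate
5 | methyl 2-hydroxy-2-(4-hydroxyphenyl)acetate (methyl 4-hydroxymandelate, racemic) | COC(=O)C(O)c1ccc(O)cc1 | starting material
6 | methyl 2-hydroxy-2-[4-(prenyloxy)phenyl]acetate (racemic) | COC(=O)C(O)c1ccc(OCC=C(C)C)cc1 | intermediate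
7 | methyl 2-[2-formyl-6-methoxy-3,5-bis(allyloxy)phenoxy]-2-[4-(prenyloxy)phenyl]acetate (racemic) | COC(=O)C(Oc1c(OC)c(OCC=C)cc(OCC=C)c1C=O)c1ccc(OCC=C(C)C)cc1 | intermediate
8 | 8-methoxy-5,7-bis(allyloxy)-2-[4-(prenyloxy)phenyl]chromane-3,4-dione (racemic, formed and consumed in the flask) | COc1c(OCC=C)cc(OCC=C)c2C(=O)C(=O)C(c3ccc(OCC=C(C)C)cc3)Oc12 | intermediate
9 | 3-hydroxy-8-methoxy-5,7-bis(allyloxy)-2-[4-(prenyloxy)phenyl]-4H-chromen-4-one | COc1c(OCC=C)cc(OCC=C)c2c(=O)c(O)c(-c3ccc(OCC=C(C)C)cc3)oc12 | intermediate
10 | 8-methoxy-3-(prenyloxy)-2-[4-(prenyloxy)phenyl]-5,7-bis(allyloxy)-4H-chromen-4-one | COc1c(OCC=C)cc(OCC=C)c2c(=O)c(OCC=C(C)C)c(-c3ccc(OCC=C(C)C)cc3)oc12 | intermediate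
11 | 5,7-dihydroxy-8-methoxy-3-(prenyloxy)-2-[4-(prenyloxy)phenyl]-4H-chromen-4-one | COc1c(O)cc(O)c2c(=O)c(OCC=C(C)C)c(-c3ccc(OCC=C(C)C)cc3)oc12 | target

Total step count: 8. Longest linear sequence: 7 (steps 1, 2, 3, 5, 6, 7, 8).

Steps most likely to fail

Step 6. The carbene may add only slowly to the doubly ortho-substituted, electron-rich aldehyde, and the acyl-anion equivalent may be diverted into hydroacylation of the neighbouring O-allyl alkene or be oxidised by traces of air. The fallback sets out from 7 and swaps the roles of the two carbonyl carbons, using known chemistry. LiAlH4 (THF, 0 °C) would reduce both carbonyl groups to 2-[2-(hydroxymethyl)-6-methoxy-3,5-bis(allyloxy)phenoxy]-2-[4-(prenyloxy)phenyl]ethan-1-ol F1. Dess–Martin periodinane (NaHCO3, CH2Cl2) would give the dialdehyde 2-[2-formyl-6-methoxy-3,5-bis(allyloxy)phenoxy]-2-[4-(prenyloxy)phenyl]acetaldehyde F2. A carbene-catalysed intramolecular aldehyde–aldehyde benzoin reaction (thiazolium salt, Et3N, THF, rt), in which the unhindered aliphatic aldehyde is the acyl-anion donor and the aryl aldehyde the acceptor, would give the acyloin 4-hydroxy-8-methoxy-5,7-bis(allyloxy)-2-[4-(prenyloxy)phenyl]chroman-3-one F3 as a mixture of diastereomers. A second Dess–Martin oxidation would give dione 8, which enolises, and the route is rejoined at 9.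

Step 8. A prenyl group may be lost by competing ionisation at palladium, above all at O3, where the flavonol oxide is a good leaving group, or the cleavage may stall at the chelated 5-O-allyl ether. The fallback sets out from 10 and replaces π-allyl ionisation by isomerisation–hydrolysis. RhCl(PPh3)3 with DABCO (EtOH/H2O, reflux) would move only the unsubstituted allyl double bonds into conjugation with oxygen, giving 8-methoxy-3-(prenyloxy)-2-[4-(prenyloxy)phenyl]-5,7-bis(prop-1-enyloxy)-4H-chromen-4-one F4; the trisubstituted prenyl alkenes should not isomerise. The two enol ethers would then be hydrolysed with 0.1 M HCl in aqueous acetone at rt, which returns to the route at 11.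

Step 5. The hindered, hydrogen-bonded phenol may attack too slowly, so that the activated mandelate ionises and is captured by the hydrazide. The fallback sets out from 6 and uses a separately made halide. CBr4/PPh3 (CH2Cl2, 0 °C) would give methyl 2-bromo-2-[4-(prenyloxy)phenyl]acetate F5, which would alkylate the phenoxide of 4 (K2CO3, DMF, rt) and return to the route at 7.

Further compounds
F1 | step 6 | 2-[2-(hydroxymethyl)-6-methoxy-3,5-bis(allyloxy)phenoxy]-2-[4-(prenyloxy)phenyl]ethan-1-ol (racemic) | OCC(Oc1c(OC)c(OCC=C)cc(OCC=C)c1CO)c1ccc(OCC=C(C)C)cc1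
F2 | step 6 | 2-[2-formyl-6-methoxy-3,5-bis(allyloxy)phenoxy]-2-[4-(prenyloxy)phenyl]acetaldehyde (racemic) | O=CC(Oc1c(OC)c(OCC=C)cc(OCC=C)c1C=O)c1ccc(OCC=C(C)C)cc1
F3 | step 6 | 4-hydroxy-8-methoxy-5,7-bis(allyloxy)-2-[4-(prenyloxy)phenyl]chroman-3-one (mixture of diastereomers) | COc1c(OCC=C)cc(OCC=C)c2C(O)C(=O)C(c3ccc(OCC=C(C)C)cc3)Oc12
F4 | step 8 | 8-methoxy-3-(prenyloxy)-2-[4-(prenyloxy)phenyl]-5,7-bis(prop-1-enyloxy)-4H-chromen-4-one (E/Z mixture) | COc1c(OC=CC)cc(OC=CC)c2c(=O)c(OCC=C(C)C)c(-c3ccc(OCC=C(C)C)cc3)oc12
F5 | step 5 | methyl 2-bromo-2-[4-(prenyloxy)phenyl]acetate (racemic) | COC(=O)C(Br)c1ccc(OCC=C(C)C)cc1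
A1 | direct plan | 1-[2-hydroxy-3-methoxy-4-(SEM-oxy)phenyl]ethan-1-one | CC(=O)c1ccc(OCOCC[Si](C)(C)C)c(OC)c1O
A2 | direct plan | 4-(prenyloxy)benzaldehyde | CC(C)=CCOc1ccc(C=O)cc1
A3 | direct plan | (E)-1-[2-hydroxy-3-methoxy-4-(SEM-oxy)phenyl]-3-[4-(prenyloxy)phenyl]prop-2-en-1-one | COc1c(OCOCC[Si](C)(C)C)ccc(C(=O)/C=C/c2ccc(OCC=C(C)C)cc2)c1O
A4 | direct plan | 3-hydroxy-8-methoxy-2-[4-(prenyloxy)phenyl]-7-(SEM-oxy)-4H-chromen-4-one | COc1c(OCOCC[Si](C)(C)C)ccc2c(=O)c(O)c(-c3ccc(OCC=C(C)C)cc3)oc12
A5 | direct plan | 8-methoxy-3-(prenyloxy)-2-[4-(prenyloxy)phenyl]-7-(SEM-oxy)-4H-chromen-4-one | COc1c(OCOCC[Si](C)(C)C)ccc2c(=O)c(OCC=C(C)C)c(-c3ccc(OCC=C(C)C)cc3)oc12
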